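## Retrosynthetic overview

1. The target comes from global O-debenzylation of a tetrabenzyl flavanone. Ring C (the pyranone) is closed last, by a catalyst-controlled intramolecular oxa-Michael addition of the ring A phenol to a Knoevenagel alkylidene β-keto ester; loss of the tert-butyl ester follows. This sets C2 as S.
2. The alkylidene comes from Knoevenagel union of a cis-benzodioxane aldehyde with a ring A β-keto ester, made in three steps from 2,4,6-trihydroxyacetophenone.
3. The cis-benzodioxane comes from a trans-epoxide (Sharpless epoxidation of O-benzylconiferyl alcohol, which sets both dioxane centres) and 4-fluoro-3-hydroxybenzaldehyde: phenoxide SN2 at the benzylic carbon (inversion), then SNAr closure para to CHO (retention).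
4. Ring order: oxirane, then the 1,4-dioxane ring, then pyranone ring C. Three branches of 4, 1 and 3 steps converge in steps 6 and 10.

Assumption: the quinidine-derived thiourea is taken to give the 2S chromanone and its quinine-derived pseudoenantiomer the 2R. The sense is checked on 17 by CD against the sample made with the other catalyst, which is used instead if the sense is reversed.

## Route

Step 1
Reactants: 1 4-(benzyloxy)-3-methoxybenzaldehyde
Product: 2 ethyl (2E)-3-[4-(benzyloxy)-3-methoxyphenyl]prop-2-enoate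
Conditions: (EtO)2P(O)CH2CO2Et, NaH, THF, 0 °C to rt
Reagents that add atoms: triethyl phosphonoacetate, CCOC(=O)CP(=O)(OCC)OCC
Why: Horner–Wadsworth–Emmons olefination of a non-enolisable aryl aldehyde with a stabilised phosphonate anion gives the (E)-cinnamate almost exclusively; no stereocentre is formed.

Step 2
Reactants: 2 ethyl (2E)-3-[4-(benzyloxy)-3-methoxyphenyl]prop-2-enoate
Product: 3 (2E)-3-[4-(benzyloxy)-3-methoxyphenyl]prop-2-en-1-ol
Conditions: iBu2AlH (2.5 equiv), CH2Cl2, −78 to 0 °C; aq. potassium sodium tartrate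
Reagents that add atoms: none
Why: Hydride reduction with iBu2AlH takes the conjugated ester 1,2-selectively to the allylic alcohol at low temperature and leaves the alkene and the benzyl ether alone.

Step 3
Reactants: 3 (2E)-3-[4-(benzyloxy)-3-methoxyphenyl]prop-2-en-1-ol
Product: 4 [(2R,3R)-3-[4-(benzyloxy)-3-methoxyphenyl]oxiran-2-yl]methanol
Conditions: Ti(OiPr)4 (10 mol %), D-(−)-diisopropyl tartrate (12 mol %), t-BuOOH (2 equiv, decane), 4 Å molecular sieves, CH2Cl2, −20 °C; aq. NaOH/NaCl work-up
Reagents that add atoms: tert-butyl hydroperoxide, CC(C)(C)OO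
Why: Sharpless asymmetric epoxidation, in which the titanium tartrate complex binds the allylic alcohol and delivers the peroxide oxygen to one alkene face; the D-(−)-tartrate gives the (2R,3R)-trans-epoxy alcohol (the L-(+)-ester gives the (2S,3S) series with (E)-cinnamyl alcohols), which fixes both future dioxane centres, and the catalytic sieve protocol with a non-acidic work-up spares the acid-labile electron-rich benzylic epoxide.

Step 4
Reactants: 4 [(2R,3R)-3-[4-(benzyloxy)-3-methoxyphenyl]oxiran-2-yl]methanol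
Product: 5 (2R,3R)-2-[(benzyloxy)methyl]-3-[4-(benzyloxy)-3-methoxyphenyl]oxirane
Conditions: NaH, BnBr, tetrabutylammonium iodide (cat.), THF, 0 °C to rt
Reagents that add atoms: benzyl bromide, BrCc1ccccc1
Why: Williamson etherification of the primary alkoxide is fast at 0 °C with iodide catalysis, so Payne rearrangement does not compete and the epoxide centres are untouched; the benzyl ether later keeps the primary oxygen out of the ring closure.

Step 5
Reactants: 6 4-fluoro-3-methoxybenzaldehyde
Product: 7 4-fluoro-3-hydroxybenzaldehyde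
Conditions: BBr3, CH2Cl2, −78 °C to rt; H2O
Reagents that add atoms: none
Why: Lewis-acid ether cleavage, in which BBr3 coordinates the methoxy oxygen and bromide removes the methyl group by SN2; the aryl fluoride and, after hydrolysis, the aldehyde survive.

Step 6
Reactants: 5 (2R,3R)-2-[(benzyloxy)methyl]-3-[4-(benzyloxy)-3-methoxyphenyl]oxirane; 7 4-fluoro-3-hydroxybenzaldehyde
Product: 9 (2R,3S)-2-[(benzyloxy)methyl]-3-[4-(benzyloxy)-3-methoxyphenyl]-2,3-dihydro-1,4-benzodioxine-6-carbaldehyde, via ring-opened fluoro hydroxy ether 8 (not isolated)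
Conditions: Cs2CO3 (2.2 equiv), DMSO, 70 °C, then 95 °C
Reagents that add atoms: none
Why: The caesium phenoxide of 7 opens the epoxide by SN2 at the electronically activated benzylic carbon with inversion (the R epoxide carbon becomes the S aryloxy carbon), and the C2 alkoxide so released closes the six-membered ring by intramolecular SNAr on the C–F bond para to the formyl group with retention at C2; the trans-epoxide thus becomes the cis-benzodioxane, with the aryl-bearing oxygen meta and the CH2O-bearing oxygen para to CHO.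

Step 7
Reactants: 10 1-(2,4,6-trihydroxyphenyl)ethan-1-one
Product: 11 1-[2,4-bis(benzyloxy)-6-hydroxyphenyl]ethan-1-one
Conditions: BnBr (2.1 equiv), K2CO3, DMF, rt
Reagents that add atoms: benzyl bromide, BrCc1ccccc1
Why: Williamson benzylation; the hydroxyl that is hydrogen-bonded to the acetyl carbonyl is the least nucleophilic of the three, so two equivalents of benzyl bromide etherify the other two and leave the chelated phenol free.

Step 8
Reactants: 11 1-[2,4-bis(benzyloxy)-6-hydroxyphenyl]ethan-1-one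
Product: 12 2-acetyl-3,5-bis(benzyloxy)phenyl tert-butyl carbonate
Conditions: Boc2O (1.3 equiv), DMAP (10 mol %), MeCN, rt
Reagents that add atoms: di-tert-butyl dicarbonate, CC(C)(C)OC(=O)OC(=O)OC(C)(C)C
Why: DMAP-catalysed acylation (nucleophilic catalysis) of the remaining phenol gives the aryl tert-butyl carbonate and places the future ester carbon next to the acetyl group.

Step 9
Reactants: 12 2-acetyl-3,5-bis(benzyloxy)phenyl tert-butyl carbonate
Product: 13 tert-butyl 3-[2,4-bis(benzyloxy)-6-hydroxyphenyl]-3-oxopropanoate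
Conditions: LiN(SiMe3)2 (2.5 equiv), THF, −78 to 0 °C; cold 1 M HCl
Reagents that add atoms: none
Why: Baker–Venkataraman-type O-to-C acyl transfer, in which the kinetic lithium enolate of the methyl ketone attacks the neighbouring carbonate carbonyl through a six-membered transition state and expels the phenoxide; this gives the β-keto ester with the phenol free, and the bulky tert-butyl ester does not lactonise to the 4-hydroxycoumarin below 0 °C.

Step 10
Reactants: 9 (2R,3S)-2-[(benzyloxy)methyl]-3-[4-(benzyloxy)-3-methoxyphenyl]-2,3-dihydro-1,4-benzodioxine-6-carbaldehyde; 13 tert-butyl 3-[2,4-bis(benzyloxy)-6-hydroxyphenyl]-3-oxopropanoate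
Product: 14 tert-butyl 2-[2,4-bis(benzyloxy)-6-hydroxybenzoyl]-3-{(2R,3S)-2-[(benzyloxy)methyl]-3-[4-(benzyloxy)-3-methoxyphenyl]-2,3-dihydro-1,4-benzodioxin-6-yl}prop-2-enoate
Conditions: piperidine (20 mol %), AcOH (20 mol %), 4 Å molecular sieves, toluene, rt
Reagents that add atoms: none
Why: Knoevenagel condensation through the piperidinium iminium ion of the aldehyde and the enol of the β-keto ester, driven by the sieves; the tert-butyl ester and the hydrogen-bonded phenol make the alkylidene isolable without premature racemic ring closure, and the dioxane centres are inert because the guaiacyl oxygen is benzylated.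

Step 11
Reactants: 14 tert-butyl 2-[2,4-bis(benzyloxy)-6-hydroxybenzoyl]-3-{(2R,3S)-2-[(benzyloxy)methyl]-3-[4-(benzyloxy)-3-methoxyphenyl]-2,3-dihydro-1,4-benzodioxin-6-yl}prop-2-enoate
Product: 17 (2S)-5,7-bis(benzyloxy)-2-{(2R,3S)-2-[(benzyloxy)methyl]-3-[4-(benzyloxy)-3-methoxyphenyl]-2,3-dihydro-1,4-benzodioxin-6-yl}-2,3-dihydro-4H-chromen-4-one, via tert-butyl 4-oxochromane-3-carboxylate 15 (not isolated), via 4-oxochromane-3-carboxylic acid 16 (not isolated)
Conditions: quinidine-derived 3,5-bis(trifluoromethyl)phenyl thiourea (9-amino-9-deoxy-epi-quinidine type, 10 mol %), toluene, −25 °C; then TsOH·H2O (0.5 equiv), 80 °C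
Reagents that add atoms: none
Why: Intramolecular oxa-Michael addition under bifunctional catalysis, in which the thiourea holds the β-keto ester and the quinuclidine nitrogen activates the phenol, so the phenoxide adds to one face of the alkylidene, closes ring C and sets C2 as S under catalyst control (the remote dioxane centres give no bias); TsOH then cleaves the tert-butyl ester through its enol and the β-keto acid loses CO2, which removes the C3 centre under conditions that 4'-alkoxyflavanones, and hence both benzylic aryl ether centres, are expected to tolerate.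

Step 12
Reactants: 17 (2S)-5,7-bis(benzyloxy)-2-{(2R,3S)-2-[(benzyloxy)methyl]-3-[4-(benzyloxy)-3-methoxyphenyl]-2,3-dihydro-1,4-benzodioxin-6-yl}-2,3-dihydro-4H-chromen-4-one
Product: 18 (2S)-5,7-dihydroxy-2-[(2R,3S)-3-(4-hydroxy-3-methoxyphenyl)-2-(hydroxymethyl)-2,3-dihydro-1,4-benzodioxin-6-yl]-2,3-dihydro-4H-chromen-4-one (isocisilandrin)
Conditions: H2 (1 atm), 10% Pd/C, EtOAc–MeOH, rt
Reagents that add atoms: none
Why: Catalytic hydrogenolysis removes the four O-benzyl groups under neutral conditions at room temperature, where the flavanone carbonyl, the cyclic benzylic C–O bonds and all three stereocentres are stable; no acid or base is present, so C2 cannot epimerise through the chalcone and the cis-dioxane cannot open through a quinone methide.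

## Compound list

1 | 4-(benzyloxy)-3-methoxybenzaldehyde | COc1cc(C=O)ccc1OCc1ccccc1 | starting material
2 | ethyl (2E)-3-[4-(benzyloxy)-3-methoxyphenyl]prop-2-enoate | CCOC(=O)/C=C/c1ccc(OCc2ccccc2)c(OC)c1 | intermediate
3 | (2E)-3-[4-(benzyloxy)-3-methoxyphenyl]prop-2-en-1-ol | OC/C=C/c1ccc(OCc2ccccc2)c(OC)c1 | intermediate
4 | [(2R,3R)-3-[4-(benzyloxy)-3-methoxyphenyl]oxiran-2-yl]methanol | COc1cc([C@H]2O[C@@H]2CO)ccc1OCc1ccccc1 | intermediate
5 | (2R,3R)-2-[(benzyloxy)methyl]-3-[4-(benzyloxy)-3-methoxyphenyl]oxirane | COc1cc([C@H]2O[C@@H]2COCc2ccccc2)ccc1OCc1ccccc1 | intermediate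
6 | 4-fluoro-3-methoxybenzaldehyde | COc1cc(C=O)ccc1F | starting material
7 | 4-fluoro-3-hydroxybenzaldehyde | Oc1cc(C=O)ccc1F | intermediate
8 | 3-{(1S,2R)-3-(benzyloxy)-1-[4-(benzyloxy)-3-methoxyphenyl]-2-hydroxypropoxy}-4-fluorobenzaldehyde | COc1cc([C@H](Oc2cc(C=O)ccc2F)[C@H](O)COCc2ccccc2)ccc1OCc1ccccc1 | intermediate
9 | (2R,3S)-2-[(benzyloxy)methyl]-3-[4-(benzyloxy)-3-methoxyphenyl]-2,3-dihydro-1,4-benzodioxine-6-carbaldehyde | COc1cc([C@@H]2Oc3cc(C=O)ccc3O[C@@H]2COCc2ccccc2)ccc1OCc1ccccc1 | intermediate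
10 | 1-(2,4,6-trihydroxyphenyl)ethan-1-one | CC(=O)c1c(O)cc(O)cc1O | starting material
11 | 1-[2,4-bis(benzyloxy)-6-hydroxyphenyl]ethan-1-one | CC(=O)c1c(O)cc(OCc2ccccc2)cc1OCc1ccccc1 | intermediate
12 | 2-acetyl-3,5-bis(benzyloxy)phenyl tert-butyl carbonate | CC(=O)c1c(OC(=O)OC(C)(C)C)cc(OCc2ccccc2)cc1OCc1ccccc1 | intermediate
13 | tert-butyl 3-[2,4-bis(benzyloxy)-6-hydroxyphenyl]-3-oxopropanoate | CC(C)(C)OC(=O)CC(=O)c1c(O)cc(OCc2ccccc2)cc1OCc1ccccc1 | intermediate
14 | tert-butyl 2-[2,4-bis(benzyloxy)-6-hydroxybenzoyl]-3-{(2R,3S)-2-[(benzyloxy)methyl]-3-[4-(benzyloxy)-3-methoxyphenyl]-2,3-dihydro-1,4-benzodioxin-6-yl}prop-2-enoate (alkene isomers, geometry not fixed) | COc1cc([C@@H]2Oc3cc(C=C(C(=O)OC(C)(C)C)C(=O)c4c(O)cc(OCc5ccccc5)cc4OCc4ccccc4)ccc3O[C@@H]2COCc2ccccc2)ccc1OCc1ccccc1 | intermediate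
15 | tert-butyl (2S)-5,7-bis(benzyloxy)-2-{(2R,3S)-2-[(benzyloxy)methyl]-3-[4-(benzyloxy)-3-methoxyphenyl]-2,3-dihydro-1,4-benzodioxin-6-yl}-4-oxo-3,4-dihydro-2H-chromene-3-carboxylate (C3 labile) | COc1cc([C@@H]2Oc3cc([C@@H]4C(C(=O)OC(C)(C)C)C(=O)c5c(OCc6ccccc6)cc(OCc6ccccc6)cc5O4)ccc3O[C@@H]2COCc2ccccc2)ccc1OCc1ccccc1 | intermediate
16 | (2S)-5,7-bis(benzyloxy)-2-{(2R,3S)-2-[(benzyloxy)methyl]-3-[4-(benzyloxy)-3-methoxyphenyl]-2,3-dihydro-1,4-benzodioxin-6-yl}-4-oxo-3,4-dihydro-2H-chromene-3-carboxylic acid (C3 labile) | COc1cc([C@@H]2Oc3cc([C@@H]4C(C(=O)O)C(=O)c5c(OCc6ccccc6)cc(OCc6ccccc6)cc5O4)ccc3O[C@@H]2COCc2ccccc2)ccc1OCc1ccccc1 | intermediate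
17 | (2S)-5,7-bis(benzyloxy)-2-{(2R,3S)-2-[(benzyloxy)methyl]-3-[4-(benzyloxy)-3-methoxyphenyl]-2,3-dihydro-1,4-benzodioxin-6-yl}-2,3-dihydro-4H-chromen-4-one | COc1cc([C@@H]2Oc3cc([C@@H]4CC(=O)c5c(OCc6ccccc6)cc(OCc6ccccc6)cc5O4)ccc3O[C@@H]2COCc2ccccc2)ccc1OCc1ccccc1 | intermediate
18 | (2S)-5,7-dihydroxy-2-[(2R,3S)-3-(4-hydroxy-3-methoxyphenyl)-2-(hydroxymethyl)-2,3-dihydro-1,4-benzodioxin-6-yl]-2,3-dihydro-4H-chromen-4-one (isocisilandrin) | COc1cc([C@@H]2Oc3cc([C@@H]4CC(=O)c5c(O)cc(O)cc5O4)ccc3O[C@@H]2CO)ccc1O | target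

## Step count and risks

Total step count: 12.
Longest linear sequence: 8 steps (steps 1, 2, 3, 4, 6, 10, 11, 12), which is two thirds of the total.

**Step 3.** The electron-rich epoxy alcohol 4 may open at the benzylic carbon under the titanium Lewis acid or during work-up. The fallback sets out from allylic alcohol 3 and avoids both the Lewis acid and the free hydroxyl. Benzylation of 3 (NaH, BnBr, THF) gives (E)-1-(benzyloxy)-4-[3-(benzyloxy)prop-1-en-1-yl]-2-methoxybenzene F1. Dioxirane epoxidation of F1 follows, with the D-fructose-derived Shi ketone (30 mol %), KHSO5 (as the triple salt 2KHSO5·KHSO4·K2SO4), K2CO3 buffer at pH about 10.5, MeCN–dimethoxymethane–water, 0 °C. This ketone gives (R,R)-epoxides from trans-β-substituted styrenes, so the product is the protected epoxide itself. The fallback comes back to the route at 5, and step 4 is then not needed.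

**Step 6.** The phenoxide may open the internal epoxide too slowly, so that oligomerisation of 7 by intermolecular SNAr or attack at C2 competes, or the one-pot closure may be unclean. The fallback sets out from the unprotected epoxy alcohol 4 together with 7. Opening is mediated by Ti(OiPr)4 (1.5 equiv, CH2Cl2, rt); chelation of the epoxy alkoxide to titanium directs the phenol to C3 with inversion at room temperature. This gives 3-{(1S,2R)-1-[4-(benzyloxy)-3-methoxyphenyl]-2,3-dihydroxypropoxy}-4-fluorobenzaldehyde F2. Primary-selective monobenzylation of F2 (Ag2O, BnBr, CH2Cl2) gives the hydroxy ether, now isolated and purified. The fallback comes back to the route at 8, which is closed to 9 in a separate operation (Cs2CO3, DMSO, 95 °C).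

**Step 11.** Catalyst control may be insufficient with this hindered, doubly ortho-substituted aryl ketone, or the TsOH treatment may epimerise a benzylic aryl ether centre. The fallback sets out from aldehyde 9 and acetophenone 11 and uses neither the ester activator nor acid. Claisen–Schmidt condensation (KOH, EtOH, rt) gives (2E)-1-[2,4-bis(benzyloxy)-6-hydroxyphenyl]-3-{(2R,3S)-2-[(benzyloxy)methyl]-3-[4-(benzyloxy)-3-methoxyphenyl]-2,3-dihydro-1,4-benzodioxin-6-yl}prop-2-en-1-one F3. Its intramolecular oxa-Michael closure with NaOAc in refluxing EtOH gives the 2S flavanone together with its diastereomer, the (2R)-epimer of the tetrabenzyl flavanone F4. The two are separated by preparative HPLC, and F4 is returned to the same NaOAc conditions, where it re-equilibrates through the chalcone. The fallback comes back to the route at 17.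

## Further compounds

F1 | step 3 | (E)-1-(benzyloxy)-4-[3-(benzyloxy)prop-1-en-1-yl]-2-methoxybenzene | COc1cc(/C=C/COCc2ccccc2)ccc1OCc1ccccc1
F2 | step 6 | 3-{(1S,2R)-1-[4-(benzyloxy)-3-methoxyphenyl]-2,3-dihydroxypropoxy}-4-fluorobenzaldehyde | COc1cc([C@H](Oc2cc(C=O)ccc2F)[C@H](O)CO)ccc1OCc1ccccc1
F3 | step 11 | (2E)-1-[2,4-bis(benzyloxy)-6-hydroxyphenyl]-3-{(2R,3S)-2-[(benzyloxy)methyl]-3-[4-(benzyloxy)-3-methoxyphenyl]-2,3-dihydro-1,4-benzodioxin-6-yl}prop-2-en-1-one | COc1cc([C@@H]2Oc3cc(/C=C/C(=O)c4c(O)cc(OCc5ccccc5)cc4OCc4ccccc4)ccc3O[C@@H]2COCc2ccccc2)ccc1OCc1ccccc1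
F4 | step 11 | (2R)-5,7-bis(benzyloxy)-2-{(2R,3S)-2-[(benzyloxy)methyl]-3-[4-(benzyloxy)-3-methoxyphenyl]-2,3-dihydro-1,4-benzodioxin-6-yl}-2,3-dihydro-4H-chromen-4-one | COc1cc([C@@H]2Oc3cc([C@H]4CC(=O)c5c(OCc6ccccc6)cc(OCc6ccccc6)cc5O4)ccc3O[C@@H]2COCc2ccccc2)ccc1OCc1ccccc1
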